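## Retrosynthetic overview

1. Iridal ← selective reduction of the saturated aldehyde ← glycol cleavage of a cyclohepta-fused 1,2-diol. The temporary seven-membered ring ties the future CHO carbon to the side chain on the neighbouring ring carbon, so the tetrasubstituted enal is Z by construction.
2. Key late step: B-alkyl Suzuki coupling of a C16 bicyclic primary iodide with a C14 (1E,5E)-alkenyl iodide, three steps from the end.
3. Bicyclic iodide ← rhenium-catalysed 1,3-allylic transposition ← ring-closing metathesis ← vinyl/isopropenyl additions to a keto aldehyde ← cyclohexanone built on a quinone monoketal (asymmetric conjugate addition, two α′-alkylations, conjugate reduction, MeLi).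
4. Alkenyl iodide ← two zirconium-catalysed carboalumination/iodinations joined by a Negishi coupling (prenyl bromide, 1-(trimethylsilyl)propyne, but-3-yn-1-ol).
5. Ring order: the cyclohexane is the carbocycle of hydroquinone and is never opened; the cycloheptene is closed by metathesis and cut open again at the end.

Assumption: the facial sense of the copper/phosphoramidite addition in step 4 is taken by analogy with cyclohex-2-enone; if it proves opposite, the other ligand antipode is used.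
Assumption: operations run in one flask without isolating the intermediate count as one step.
Assumption: stereocentres that are made as epimer mixtures and erased later (the carbinol and acetal carbons of the seven-membered ring) are left undefined in the SMILES.

## Route

Step 1
Reactants: 1 hydroquinone
Product: 2 4-methoxyphenol
Conditions: MeOH, H2SO4 (cat.), NaNO2 (cat.), rt
Reagents that add atoms: methanol (CO)
Why: Nitrite-promoted, acid-catalysed mono-etherification of hydroquinone, which stops cleanly at the monomethyl ether.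

Step 2
Reactants: 2 4-methoxyphenol
Product: 3 4,4-dimethoxycyclohexa-2,5-dien-1-one
Conditions: PhI(OAc)2, MeOH, 0 °C → rt
Reagents that add atoms: methanol (CO)
Why: Oxidative dearomatisation of a para-alkoxyphenol with methanol capture gives the quinone monoketal, an achiral dienone with two homotopic enone units.

Step 3
Reactants: 4 2-(2-bromoethyl)-1,3-dioxolane
Product: 6 [2-(1,3-dioxolan-2-yl)ethyl][(trimethylsilyl)methyl]zinc, via Grignard reagent 5 (not isolated)
Conditions: Mg, THF, 25 °C; then Me3SiCH2ZnCl (1.0 equiv, premixed from Me3SiCH2MgCl and ZnCl2 in THF, 0 °C), 0 °C → rt; 1,4-dioxane, filtration; solvent exchange to toluene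
Reagents that add atoms: zinc dichloride (Cl[Zn]Cl); (trimethylsilyl)methylmagnesium chloride (C[Si](C)(C)C[Mg]Cl)
Why: Grignard formation and magnesium-to-zinc transmetalation onto the preformed (trimethylsilyl)methylzinc chloride give a mixed diorganozinc that carries one functionalised alkyl group and one non-transferable Me3SiCH2 group, and dioxane precipitates the magnesium halides so the reagent is salt-free.

Step 4
Reactants: 3 4,4-dimethoxycyclohexa-2,5-dien-1-one; 6 [2-(1,3-dioxolan-2-yl)ethyl][(trimethylsilyl)methyl]zinc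
Product: 8 (5S)-5-[2-(1,3-dioxolan-2-yl)ethyl]-4,4-dimethoxycyclohex-2-en-1-one, via zinc enolate 7 (not isolated)
Conditions: Cu(OTf)2 (2 mol %), O,O′-[(R)-1,1′-binaphthalene-2,2′-diyl] N,N-bis[(S)-1-phenylethyl]phosphoramidite (4 mol %), 6 (1.3 equiv), toluene, −30 °C; aq. NH4Cl
Reagents that add atoms: none
Why: Copper-catalysed asymmetric conjugate addition of a diorganozinc desymmetrises the dienone; the chiral phosphoramidite–copper complex selects one enantiotopic enone face and so sets C5, only the functionalised alkyl group is transferred because the Me3SiCH2–Zn bond does not transmetalate to copper, and the zinc enolate blocks a second addition.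

Step 5
Reactants: 8 (5S)-5-[2-(1,3-dioxolan-2-yl)ethyl]-4,4-dimethoxycyclohex-2-en-1-one
Product: 10 (5S,6S)-5-[2-(1,3-dioxolan-2-yl)ethyl]-4,4-dimethoxy-6-methylcyclohex-2-en-1-one, via lithium dienolate 9 (not isolated)
Conditions: LiN(iPr)2, THF, −78 °C; MeI, −78 → −30 °C
Reagents that add atoms: iodomethane (IC)
Why: Kinetic α′-enolate methylation; C6 is the only acidic position, and the new centre (mainly trans, shown) becomes planar again in step 6, so its epimer ratio does not matter.

Step 6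
Reactants: 10 (5S,6S)-5-[2-(1,3-dioxolan-2-yl)ethyl]-4,4-dimethoxy-6-methylcyclohex-2-en-1-one; 11 allyl bromide
Product: 13 (5S,6S)-6-allyl-5-[2-(1,3-dioxolan-2-yl)ethyl]-4,4-dimethoxy-6-methylcyclohex-2-en-1-one, via lithium dienolate 12 (not isolated)
Conditions: LiN(iPr)2, THF/DMPU, −78 °C; allyl bromide, −78 → 0 °C
Reagents that add atoms: none
Why: Second α′-alkylation of the cross-conjugated dienolate builds the quaternary carbon; the C5 chain sits pseudo-axial (allylic 1,2-strain with the enolate methyl) and allyl bromide attacks the opposite face, so allyl ends trans and methyl cis to the C5 chain.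

Step 7
Reactants: 13 (5S,6S)-6-allyl-5-[2-(1,3-dioxolan-2-yl)ethyl]-4,4-dimethoxy-6-methylcyclohex-2-en-1-one
Product: 15 (2S,3S)-2-allyl-3-[2-(1,3-dioxolan-2-yl)ethyl]-4,4-dimethoxy-2-methylcyclohexan-1-one, via silyl enol ether 14 (not isolated)
Conditions: [(Ph3P)CuH]6 (5 mol %), PhMe2SiH, toluene, rt; then K2CO3 (cat.), MeOH
Reagents that add atoms: none
Why: Copper hydride-catalysed conjugate reduction (1,4-hydrosilylation) saturates only the enone double bond, leaves the allyl group and touches no stereocentre.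

Step 8
Reactants: 15 (2S,3S)-2-allyl-3-[2-(1,3-dioxolan-2-yl)ethyl]-4,4-dimethoxy-2-methylcyclohexan-1-one
Product: 17 triethyl({(1S,2S,3S)-2-allyl-3-[2-(1,3-dioxolan-2-yl)ethyl]-4,4-dimethoxy-1,2-dimethylcyclohexyl}oxy)silane, via lithium alkoxide 16 (not isolated)
Conditions: MeLi, THF/Et2O, −78 °C; then Et3SiOTf (1.1 equiv), −78 → −40 °C; Et3N, aq. NaHCO3
Reagents that add atoms: methyllithium ([Li]C); triethylsilyl trifluoromethanesulfonate (CC[Si](CC)(CC)OS(=O)(=O)C(F)(F)F)
Why: 1,2-Addition of MeLi from the ketone face anti to the axial C2 methyl and away from the C3 chain (the allyl face) puts the new methyl cis to allyl and the oxygen cis to the C2 methyl, and the alkoxide is silylated in the same flask.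

Step 9
Reactants: 17 triethyl({(1S,2S,3S)-2-allyl-3-[2-(1,3-dioxolan-2-yl)ethyl]-4,4-dimethoxy-1,2-dimethylcyclohexyl}oxy)silane
Product: 19 2-{(1S,2S,6S)-2-[2-(1,3-dioxolan-2-yl)ethyl]-3,3-dimethoxy-1,6-dimethyl-6-[(triethylsilyl)oxy]cyclohexyl}ethan-1-ol, via aldehyde 18 (not isolated)
Conditions: O3, CH2Cl2/MeOH, NaHCO3, −78 °C; then NaBH4, −78 → 0 °C
Reagents that add atoms: ozone ([O-][O+]=O)
Why: Ozonolysis of the only alkene with reductive work-up shortens allyl to the 2-hydroxyethyl handle; the silyl ether and both acetals are inert.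

Step 10
Reactants: 19 2-{(1S,2S,6S)-2-[2-(1,3-dioxolan-2-yl)ethyl]-3,3-dimethoxy-1,6-dimethyl-6-[(triethylsilyl)oxy]cyclohexyl}ethan-1-ol
Product: 20 triethyl({(1S,2S,3S)-3-[2-(1,3-dioxolan-2-yl)ethyl]-2-(2-iodoethyl)-4,4-dimethoxy-1,2-dimethylcyclohexyl}oxy)silane
Conditions: I2, PPh3, imidazole, CH2Cl2, 0 °C
Reagents that add atoms: iodine ([I][I])
Why: Appel-type iodination of the primary alcohol; the tertiary oxygen is silylated, so no tetrahydrofuran can form.

Step 11
Reactants: 20 triethyl({(1S,2S,3S)-3-[2-(1,3-dioxolan-2-yl)ethyl]-2-(2-iodoethyl)-4,4-dimethoxy-1,2-dimethylcyclohexyl}oxy)silane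
Product: 21 3-{(1S,2S,3S)-2-(2-iodoethyl)-2,3-dimethyl-6-oxo-3-[(triethylsilyl)oxy]cyclohexyl}propanal
Conditions: PPTS (0.2 equiv), acetone/H2O (10:1), 40 °C
Reagents that add atoms: water (O)
Why: Mild acid hydrolysis removes the dimethyl ketal and the dioxolane together; the hindered tertiary silyl ether and the iodide survive, and the low acidity avoids epimerising the CH next to the new ketone.

Step 12
Reactants: 21 3-{(1S,2S,3S)-2-(2-iodoethyl)-2,3-dimethyl-6-oxo-3-[(triethylsilyl)oxy]cyclohexyl}propanal; 22 vinylmagnesium bromide; 23 isopropenylmagnesium bromide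
Product: 25 5-{(1S,2S,3S)-6-hydroxy-2-(2-iodoethyl)-2,3-dimethyl-6-(prop-1-en-2-yl)-3-[(triethylsilyl)oxy]cyclohexyl}pent-1-en-3-ol, via bromomagnesium alkoxide 24 (not isolated)
Conditions: CH2=CHMgBr (1.05 equiv), THF, −78 °C; then LaCl3·2LiCl, CH2=C(CH3)MgBr (3 equiv), −78 → 0 °C; aq. NH4Cl
Reagents that add atoms: none
Why: Chemoselective Grignard additions, first to the aldehyde at −78 °C and then, with the lanthanum salt suppressing enolisation, to the hindered ketone; both new carbinol centres form as mixtures and are erased in steps 14 and 25.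

Step 13
Reactants: 25 5-{(1S,2S,3S)-6-hydroxy-2-(2-iodoethyl)-2,3-dimethyl-6-(prop-1-en-2-yl)-3-[(triethylsilyl)oxy]cyclohexyl}pent-1-en-3-ol
Product: 26 (3S,4S,4aS)-4-(2-iodoethyl)-3,4,9-trimethyl-3-[(triethylsilyl)oxy]-2,3,4,4a,5,6,7,9a-octahydro-1H-benzo[7]annulene-7,9a-diol
Conditions: second-generation Grubbs catalyst (H2IMes)(PCy3)Cl2Ru=CHPh (5 mol %), CH2Cl2 (0.005 mol/L), 40 °C
Reagents that add atoms: none
Why: Ring-closing metathesis between the vinyl carbinol and the isopropenyl group closes the seven-membered ring with a trisubstituted alkene and loss of ethene.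

Step 14
Reactants: 26 (3S,4S,4aS)-4-(2-iodoethyl)-3,4,9-trimethyl-3-[(triethylsilyl)oxy]-2,3,4,4a,5,6,7,9a-octahydro-1H-benzo[7]annulene-7,9a-diol
Product: 28 7,8-O-isopropylidene acetal of (3S,4S,4aR)-4-(2-iodoethyl)-3,4,9-trimethyl-3-[(triethylsilyl)oxy]-2,3,4,4a,5,6,7,8-octahydro-1H-benzo[7]annulene-7,8-diol, via rearranged diol 27 (not isolated)
Conditions: Re2O7 (5 mol %), Me2C(OMe)2, CH2Cl2, 0 °C → rt
Reagents that add atoms: 2,2-dimethoxypropane (COC(C)(C)OC)
Why: Rhenium-oxo-catalysed 1,3-transposition of the tertiary allylic alcohol (sigmatropic shift of the perrhenate ester) moves the oxygen to C8 and the alkene to the ring fusion, acetonide trapping of the new 1,2-diol pulls the equilibrium over, and the seven-membered ring forces C8 to be cis to C4a across the tetrasubstituted alkene.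

Step 15
Reactants: 29 prenyl bromide (1-bromo-3-methylbut-2-ene); 30 1-(trimethylsilyl)propyne
Product: 32 trimethyl(6-methylhept-5-en-1-yn-1-yl)silane, via lithiated alkyne 31 (not isolated)
Conditions: n-BuLi, THF, −78 → −20 °C (on 30); then 29, −78 °C → rt
Reagents that add atoms: none
Why: Propargylic lithiation of the silylpropyne and direct (unrearranged) substitution of the allylic bromide; the silyl group keeps the nucleophile propargylic.

Step 16
Reactants: 32 trimethyl(6-methylhept-5-en-1-yn-1-yl)silane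
Product: 33 6-methylhept-5-en-1-yne
Conditions: K2CO3 (cat.), MeOH, rt
Reagents that add atoms: none
Why: Base-catalysed methanolysis of the alkynyl–silicon bond frees the terminal alkyne.

Step 17
Reactants: 33 6-methylhept-5-en-1-yne
Product: 35 (1E)-1-iodo-2,6-dimethylhepta-1,5-diene, via alkenylalane 34 (not isolated)
Conditions: Me3Al, Cp2ZrCl2 (25 mol %), CH2Cl2, 0 °C → rt; then I2, THF, −30 → 0 °C
Reagents that add atoms: trimethylaluminium (C[Al](C)C); iodine ([I][I])
Why: Negishi zirconium-catalysed carboalumination adds methyl and aluminium syn across the terminal alkyne (methyl to the internal carbon), and iodinolysis with retention gives the E-alkenyl iodide.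

Step 18
Reactants: 36 but-3-yn-1-ol
Product: 39 4-(trimethylsilyl)but-3-yn-1-ol, via dilithium alkynide alkoxide 37 (not isolated), via bis-silyl compound 38 (not isolated)
Conditions: n-BuLi (2.2 equiv), THF, −78 °C; Me3SiCl (2.2 equiv), −78 °C → rt; then aq. HCl (1 mol/L)
Reagents that add atoms: chlorotrimethylsilane (C[Si](C)(C)Cl)
Why: Double deprotonation and double silylation, then selective acid hydrolysis of the labile silyl ether, leaves the alkyne carbon protected.

Step 19
Reactants: 39 4-(trimethylsilyl)but-3-yn-1-ol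
Product: 40 (4-iodobut-1-yn-1-yl)trimethylsilane
Conditions: I2, PPh3, imidazole, CH2Cl2, 0 °C
Reagents that add atoms: iodine ([I][I])
Why: Appel-type iodination of the primary alcohol.

Step 20
Reactants: 40 (4-iodobut-1-yn-1-yl)trimethylsilane; 35 (1E)-1-iodo-2,6-dimethylhepta-1,5-diene
Product: 42 [(5E)-6,10-dimethylundeca-5,9-dien-1-yn-1-yl]trimethylsilane, via alkylzinc iodide 41 (not isolated)
Conditions: Zn dust (activated), THF, 40 °C; then 35, Pd(PPh3)4 (3 mol %), THF, rt
Reagents that add atoms: none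
Why: Zinc insertion and Negishi coupling catalysed by zerovalent palladium join the homopropargyl unit to the alkenyl iodide with retention of the E geometry.

Step 21
Reactants: 42 [(5E)-6,10-dimethylundeca-5,9-dien-1-yn-1-yl]trimethylsilane
Product: 43 (5E)-6,10-dimethylundeca-5,9-dien-1-yne
Conditions: K2CO3 (cat.), MeOH, rt
Reagents that add atoms: none
Why: Base-catalysed protodesilylation of the alkynylsilane.

Step 22
Reactants: 43 (5E)-6,10-dimethylundeca-5,9-dien-1-yne
Product: 45 (1E,5E)-1-iodo-2,6,10-trimethylundeca-1,5,9-triene, via alkenylalane 44 (not isolated)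
Conditions: Me3Al, Cp2ZrCl2 (25 mol %), CH2Cl2, 0 °C → rt; then I2, THF, −30 → 0 °C
Reagents that add atoms: trimethylaluminium (C[Al](C)C); iodine ([I][I])
Why: Second Negishi carboalumination/iodinolysis sets the new trisubstituted alkene E by syn addition and retentive iodination.

Step 23
Reactants: 28 bicyclic acetonide iodide; 45 (1E,5E)-1-iodo-2,6,10-trimethylundeca-1,5,9-triene
Product: 48 (3S,4S,4aR)-7,8-(isopropylidenedioxy)-3,4,9-trimethyl-3-[(triethylsilyl)oxy]-4-[(3E,7E)-4,8,12-trimethyltrideca-3,7,11-trien-1-yl]-2,3,4,4a,5,6,7,8-octahydro-1H-benzo[7]annulene, via alkyllithium 46 (not isolated), via lithium borate 47 (not isolated)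
Conditions: 28: t-BuLi (2.1 equiv), Et2O, −78 °C; B-MeO-9-BBN, THF, −78 °C → rt; then 45, Pd(dppf)Cl2 (5 mol %), AsPh3, aq. K3PO4, DMF, rt
Reagents that add atoms: none
Why: B-alkyl Suzuki–Miyaura coupling: iodine–lithium exchange, capture by the borinate and cross-coupling catalysed by zerovalent palladium join the C16 ring fragment to the C14 chain with retention of the E alkenyl geometry.

Step 24
Reactants: 48 coupled silyl ether acetonide
Product: 49 (3S,4S,4aR)-3,4,9-trimethyl-4-[(3E,7E)-4,8,12-trimethyltrideca-3,7,11-trien-1-yl]-2,3,4,4a,5,6,7,8-octahydro-1H-benzo[7]annulene-3,7,8-triol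
Conditions: AcOH/THF/H2O (3:1:1), 45 °C
Reagents that add atoms: none
Why: Mild acid hydrolysis removes the acetonide and the triethylsilyl ether without touching the trisubstituted alkenes.

Step 25
Reactants: 49 triol
Product: 50 (2Z)-2-{(2R,3S,4S)-4-hydroxy-3,4-dimethyl-2-(3-oxopropyl)-3-[(3E,7E)-4,8,12-trimethyltrideca-3,7,11-trien-1-yl]cyclohexylidene}propanal
Conditions: NaIO4, THF/pH 7 buffer, 0 °C
Reagents that add atoms: none
Why: Malaprade glycol cleavage opens the seven-membered ring; the former ring carbon next to the alkene becomes the enal CHO, cis to the ring CH as the ring demanded, so the Z geometry is fixed.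

Step 26
Reactants: 50 dialdehyde
Product: 51 iridal, (2Z)-2-{(2R,3S,4S)-4-hydroxy-2-(3-hydroxypropyl)-3,4-dimethyl-3-[(3E,7E)-4,8,12-trimethyltrideca-3,7,11-trien-1-yl]cyclohexylidene}propanal
Conditions: NaBH4 (0.5 equiv), EtOH/CH2Cl2 (3:7), −78 °C
Reagents that add atoms: none
Why: Chemoselective borohydride reduction: the saturated aldehyde is reduced far faster at −78 °C than the hindered, conjugated tetrasubstituted enal, and no stereocentre or alkene is affected.

## Compound list

1 | hydroquinone (benzene-1,4-diol) | Oc1ccc(O)cc1 | starting material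
2 | 4-methoxyphenol | COc1ccc(O)cc1 | intermediate
3 | 4,4-dimethoxycyclohexa-2,5-dien-1-one | COC1(OC)C=CC(=O)C=C1 | intermediate
4 | 2-(2-bromoethyl)-1,3-dioxolane | BrCCC1OCCO1 | starting material
5 | [2-(1,3-dioxolan-2-yl)ethyl]magnesium bromide (not isolated) | Br[Mg]CCC1OCCO1 | intermediate
6 | [2-(1,3-dioxolan-2-yl)ethyl][(trimethylsilyl)methyl]zinc | C[Si](C)(C)C[Zn]CCC1OCCO1 | intermediate
7 | (trimethylsilyl)methylzinc dienolate of 8 (not isolated) | C[Si](C)(C)C[Zn]OC1=C[C@H](CCC2OCCO2)C(OC)(OC)C=C1 | intermediate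
8 | (5S)-5-[2-(1,3-dioxolan-2-yl)ethyl]-4,4-dimethoxycyclohex-2-en-1-one | O=C1C=CC(OC)(OC)[C@@H](CCC2OCCO2)C1 | intermediate
9 | lithium dienolate of 8 (not isolated) | [Li]OC1=C[C@H](CCC2OCCO2)C(OC)(OC)C=C1 | intermediate
10 | (5S,6S)-5-[2-(1,3-dioxolan-2-yl)ethyl]-4,4-dimethoxy-6-methylcyclohex-2-en-1-one (trans, major; the 6-epimer converges in step 6) | O=C1C=CC(OC)(OC)[C@@H](CCC2OCCO2)[C@@H]1C | intermediate
11 | allyl bromide (3-bromoprop-1-ene) | C=CCBr | starting material
12 | lithium dienolate of 10 (not isolated) | [Li]OC1=C(C)[C@H](CCC2OCCO2)C(OC)(OC)C=C1 | intermediate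
13 | (5S,6S)-6-allyl-5-[2-(1,3-dioxolan-2-yl)ethyl]-4,4-dimethoxy-6-methylcyclohex-2-en-1-one (allyl trans to the C5 chain) | O=C1C=CC(OC)(OC)[C@@H](CCC2OCCO2)[C@]1(C)CC=C | intermediate
14 | dimethylphenylsilyl enol ether of 15 (not isolated) | C[Si](C)(c1ccccc1)OC1=CCC(OC)(OC)[C@@H](CCC2OCCO2)[C@]1(C)CC=C | intermediate
15 | (2S,3S)-2-allyl-3-[2-(1,3-dioxolan-2-yl)ethyl]-4,4-dimethoxy-2-methylcyclohexan-1-one | O=C1CCC(OC)(OC)[C@@H](CCC2OCCO2)[C@]1(C)CC=C | intermediate
16 | lithium (1S,2S,3S)-2-allyl-3-[2-(1,3-dioxolan-2-yl)ethyl]-4,4-dimethoxy-1,2-dimethylcyclohexan-1-olate (not isolated) | C[C@]1(O[Li])CCC(OC)(OC)[C@@H](CCC2OCCO2)[C@]1(C)CC=C | intermediate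
17 | triethyl({(1S,2S,3S)-2-allyl-3-[2-(1,3-dioxolan-2-yl)ethyl]-4,4-dimethoxy-1,2-dimethylcyclohexyl}oxy)silane (oxygen cis to the C2 methyl and the C3 chain) | C[C@]1(O[Si](CC)(CC)CC)CCC(OC)(OC)[C@@H](CCC2OCCO2)[C@]1(C)CC=C | intermediate
18 | 2-{(1S,2S,6S)-2-[2-(1,3-dioxolan-2-yl)ethyl]-3,3-dimethoxy-1,6-dimethyl-6-[(triethylsilyl)oxy]cyclohexyl}acetaldehyde (not isolated) | C[C@]1(O[Si](CC)(CC)CC)CCC(OC)(OC)[C@@H](CCC2OCCO2)[C@]1(C)CC=O | intermediate
19 | 2-{(1S,2S,6S)-2-[2-(1,3-dioxolan-2-yl)ethyl]-3,3-dimethoxy-1,6-dimethyl-6-[(triethylsilyl)oxy]cyclohexyl}ethan-1-ol | C[C@]1(O[Si](CC)(CC)CC)CCC(OC)(OC)[C@@H](CCC2OCCO2)[C@]1(C)CCO | intermediate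
20 | triethyl({(1S,2S,3S)-3-[2-(1,3-dioxolan-2-yl)ethyl]-2-(2-iodoethyl)-4,4-dimethoxy-1,2-dimethylcyclohexyl}oxy)silane | C[C@]1(O[Si](CC)(CC)CC)CCC(OC)(OC)[C@@H](CCC2OCCO2)[C@]1(C)CCI | intermediate
21 | 3-{(1S,2S,3S)-2-(2-iodoethyl)-2,3-dimethyl-6-oxo-3-[(triethylsilyl)oxy]cyclohexyl}propanal | C[C@]1(O[Si](CC)(CC)CC)CCC(=O)[C@@H](CCC=O)[C@]1(C)CCI | intermediate
22 | vinylmagnesium bromide | C=C[Mg]Br | starting material
23 | isopropenylmagnesium bromide (prop-1-en-2-ylmagnesium bromide) | CC(=C)[Mg]Br | starting material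
24 | bromomagnesium 5-{(1S,2S,3S)-2-(2-iodoethyl)-2,3-dimethyl-6-oxo-3-[(triethylsilyl)oxy]cyclohexyl}pent-1-en-3-olate (not isolated; carbinol epimers) | C[C@]1(O[Si](CC)(CC)CC)CCC(=O)[C@@H](CCC(O[Mg]Br)C=C)[C@]1(C)CCI | intermediate
25 | 5-{(1S,2S,3S)-6-hydroxy-2-(2-iodoethyl)-2,3-dimethyl-6-(prop-1-en-2-yl)-3-[(triethylsilyl)oxy]cyclohexyl}pent-1-en-3-ol (epimers at both new carbinol carbons) | C[C@]1(O[Si](CC)(CC)CC)CCC(O)(C(C)=C)[C@@H](CCC(O)C=C)[C@]1(C)CCI | intermediate
26 | (3S,4S,4aS)-4-(2-iodoethyl)-3,4,9-trimethyl-3-[(triethylsilyl)oxy]-2,3,4,4a,5,6,7,9a-octahydro-1H-benzo[7]annulene-7,9a-diol (epimers at C7 and C9a) | C[C@]1(O[Si](CC)(CC)CC)CCC2(O)C(C)=CC(O)CC[C@H]2[C@]1(C)CCI | intermediate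
27 | (3S,4S,4aR)-4-(2-iodoethyl)-3,4,9-trimethyl-3-[(triethylsilyl)oxy]-2,3,4,4a,5,6,7,8-octahydro-1H-benzo[7]annulene-7,8-diol (not isolated; epimers at C7 and C8) | C[C@]1(O[Si](CC)(CC)CC)CCC2=C(C)C(O)C(O)CC[C@H]2[C@]1(C)CCI | intermediate
28 | 7,8-O-isopropylidene acetal of 27 (epimers at C7 and C8) | C[C@]1(O[Si](CC)(CC)CC)CCC2=C(C)C3OC(C)(C)OC3CC[C@H]2[C@]1(C)CCI | intermediate
29 | prenyl bromide (1-bromo-3-methylbut-2-ene) | CC(C)=CCBr | starting material
30 | 1-(trimethylsilyl)propyne | CC#C[Si](C)(C)C | starting material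
31 | [3-(trimethylsilyl)prop-2-yn-1-yl]lithium (not isolated) | [Li]CC#C[Si](C)(C)C | intermediate
32 | trimethyl(6-methylhept-5-en-1-yn-1-yl)silane | CC(C)=CCCC#C[Si](C)(C)C | intermediate
33 | 6-methylhept-5-en-1-yne | CC(C)=CCCC#C | intermediate
34 | dimethyl[(1E)-2,6-dimethylhepta-1,5-dien-1-yl]alumane (not isolated) | C[Al](C)/C=C(\C)CCC=C(C)C | intermediate
35 | (1E)-1-iodo-2,6-dimethylhepta-1,5-diene | I/C=C(\C)CCC=C(C)C | intermediate
36 | but-3-yn-1-ol | C#CCCO | starting material
37 | dilithium salt of but-3-yn-1-ol (alkynide and alkoxide; not isolated) | [Li]C#CCCO[Li] | intermediate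
38 | trimethyl{[4-(trimethylsilyl)but-3-yn-1-yl]oxy}silane (not isolated) | C[Si](C)(C)C#CCCO[Si](C)(C)C | intermediate
39 | 4-(trimethylsilyl)but-3-yn-1-ol | C[Si](C)(C)C#CCCO | intermediate
40 | (4-iodobut-1-yn-1-yl)trimethylsilane | C[Si](C)(C)C#CCCI | intermediate
41 | [4-(trimethylsilyl)but-3-yn-1-yl]zinc iodide (not isolated) | C[Si](C)(C)C#CCC[Zn]I | intermediate
42 | [(5E)-6,10-dimethylundeca-5,9-dien-1-yn-1-yl]trimethylsilane | C[Si](C)(C)C#CCC/C=C(\C)CCC=C(C)C | intermediate
43 | (5E)-6,10-dimethylundeca-5,9-dien-1-yne | C#CCC/C=C(\C)CCC=C(C)C | intermediate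
44 | dimethyl[(1E,5E)-2,6,10-trimethylundeca-1,5,9-trien-1-yl]alumane (not isolated) | C[Al](C)/C=C(\C)CC/C=C(\C)CCC=C(C)C | intermediate
45 | (1E,5E)-1-iodo-2,6,10-trimethylundeca-1,5,9-triene | I/C=C(\C)CC/C=C(\C)CCC=C(C)C | intermediate
46 | alkyllithium from 28 (lithium in place of iodine; not isolated) | C[C@]1(O[Si](CC)(CC)CC)CCC2=C(C)C3OC(C)(C)OC3CC[C@H]2[C@]1(C)CC[Li] | intermediate
47 | lithium B-alkyl-B-methoxy-9-borabicyclo[3.3.1]nonane borate from 46 (not isolated) | [Li+].C[C@]1(O[Si](CC)(CC)CC)CCC2=C(C)C3OC(C)(C)OC3CC[C@H]2[C@]1(C)CC[B-]1(OC)C2CCCC1CCC2 | intermediate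
48 | (3S,4S,4aR)-7,8-(isopropylidenedioxy)-3,4,9-trimethyl-3-[(triethylsilyl)oxy]-4-[(3E,7E)-4,8,12-trimethyltrideca-3,7,11-trien-1-yl]-2,3,4,4a,5,6,7,8-octahydro-1H-benzo[7]annulene (epimers at C7 and C8) | C[C@]1(O[Si](CC)(CC)CC)CCC2=C(C)C3OC(C)(C)OC3CC[C@H]2[C@]1(C)CC/C=C(\C)CC/C=C(\C)CCC=C(C)C | intermediate
49 | (3S,4S,4aR)-3,4,9-trimethyl-4-[(3E,7E)-4,8,12-trimethyltrideca-3,7,11-trien-1-yl]-2,3,4,4a,5,6,7,8-octahydro-1H-benzo[7]annulene-3,7,8-triol (epimers at C7 and C8) | C[C@]1(O)CCC2=C(C)C(O)C(O)CC[C@H]2[C@]1(C)CC/C=C(\C)CC/C=C(\C)CCC=C(C)C | intermediate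
50 | (2Z)-2-{(2R,3S,4S)-4-hydroxy-3,4-dimethyl-2-(3-oxopropyl)-3-[(3E,7E)-4,8,12-trimethyltrideca-3,7,11-trien-1-yl]cyclohexylidene}propanal | CC(C)=CCC/C(C)=C/CC/C(C)=C/CC[C@@]1(C)[C@H](CCC=O)/C(=C(/C)C=O)CC[C@]1(C)O | intermediate
51 | iridal, (2Z)-2-{(2R,3S,4S)-4-hydroxy-2-(3-hydroxypropyl)-3,4-dimethyl-3-[(3E,7E)-4,8,12-trimethyltrideca-3,7,11-trien-1-yl]cyclohexylidene}propanal | CC(C)=CCC/C(C)=C/CC/C(C)=C/CC[C@@]1(C)[C@H](CCCO)/C(=C(/C)C=O)CC[C@]1(C)O | target

## Step count

Total: 26 steps.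
Longest linear sequence: 17 steps (steps 1, 2, 4–14, 23–26). The chain branch (steps 15–22) and the zinc reagent (step 3) run in parallel.

## Steps most likely to fail

Step 4 (asymmetric conjugate addition). The β-carbon is flanked by the ketal, and the zinc reagent is Grignard-derived and carries a dummy ligand, so conversion and enantiomeric excess are at risk. The fallback sets out from 3 and comes back at 8 and replaces the organozinc by an alkene-derived alkylzirconium nucleophile. Commercial 2-vinyl-1,3-dioxolane is hydrozirconated with Cp2Zr(H)Cl (CH2Cl2, rt) to chlorobis(cyclopentadienyl)[2-(1,3-dioxolan-2-yl)ethyl]zirconium F1. F1 is added to 3 under monovalent-copper catalysis (CuCl, AgOTf, the same phosphoramidite, Et2O, rt), and aqueous work-up gives 8.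

Step 8 (MeLi addition). The facial selectivity next to the quaternary carbon is predicted, not precedented; attack on the other face gives the epimeric tertiary alcohol.

Step 14 (rhenium-catalysed transposition with acetonide trapping). The catalyst may ionise the doubly allylic system (dienes, scrambling) or move the secondary hydroxyl instead. The fallback sets out from 26 and comes back at 28, through 27, using an oxidative transposition. Ac2O/pyridine acetylates only the secondary allylic hydroxyl to give the 7-O-acetate of 26 F2. C5H5NH[CrO3Cl] in CH2Cl2 (Babler–Dauben oxidative 1,3-transposition of the tertiary allylic alcohol) gives the 7-acetoxy-8-oxo enone with the ring-fusion tetrasubstituted alkene F3. i-Bu2AlH (CH2Cl2, −78 °C) reduces the ketone and removes the acetate to give diol 27, and Me2C(OMe)2/PPTS converts 27 into 28.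

## Further compounds

F1 | step 4 | chlorobis(cyclopentadienyl)[2-(1,3-dioxolan-2-yl)ethyl]zirconium | Cl[Zr](CCC1OCCO1)(C1C=CC=C1)C1C=CC=C1
F2 | step 14 | 7-O-acetate of 26 | C[C@]1(O[Si](CC)(CC)CC)CCC2(O)C(C)=CC(OC(C)=O)CC[C@H]2[C@]1(C)CCI
F3 | step 14 | (3S,4S,4aR)-7-acetoxy-4-(2-iodoethyl)-3,4,9-trimethyl-3-[(triethylsilyl)oxy]-1,2,3,4,4a,5,6,7-octahydro-8H-benzo[7]annulen-8-one | C[C@]1(O[Si](CC)(CC)CC)CCC2=C(C)C(=O)C(OC(C)=O)CC[C@H]2[C@]1(C)CCI
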